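The route rests on cutting the C1–C5 and C8–C9 bonds (daucane numbering) of the hydroazulene. Its seven-membered ring divides into a three-carbon unit C1–C10–C9 whose central carbon C10 is oxygenated and a four-carbon unit C5–C6–C7–C8 oxygenated at C6, joined through C2–C3–C4. The key step is therefore an intramolecular (4+3) cycloaddition of a 2-ethoxyallyl cation onto a 2-silyloxydiene: it closes the cyclopentane and the cycloheptane at once and sets C1, C5 and C8. The precursor is an acyclic chain made from (S)-terpinen-4-ol, in which a diisopropylsilylene ring ties the C4 oxygen to the C6 dienol oxygen.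

Key step: step 6

Remark: daucane numbering is used (C1 quaternary ring-fusion carbon with methyl C15; C2, C3; C4 carbinol with isopropyl; C5 ring-fusion CH; C6; C7; C8 with methyl C14; C9; C10), β is the face of C15, and (S)-(+)-terpinen-4-ol is assumed to be bought in high enantiomeric purity.

Step 1
Reactants: 1 (S)-(+)-terpinen-4-ol
Product: 3 (3S)-3-hydroxy-6-oxo-3-(propan-2-yl)heptanal, via secondary ozonide 2 (not isolated)
Conditions: O3, CH2Cl2, −78 °C; then Me2S, −78 °C to rt
Reagents that add atoms: ozone, [O-][O+]=O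
Why: Ozonolysis with reductive work-up cleaves the only C=C bond into the methyl ketone (future C1/C15) and the aldehyde (future C6), while the tertiary carbinol centre (future C4) is not touched.

Step 2
Reactants: 3 (3S)-3-hydroxy-6-oxo-3-(propan-2-yl)heptanal
Product: 4 (5S,8E)-5,7-dihydroxy-5-(propan-2-yl)dec-8-en-2-one (both C7 epimers)
Conditions: (E)-1-bromoprop-1-ene, CrCl2 (4 equiv), NiCl2 (2 mol%), DMSO/DMF, rt
Reagents that add atoms: (E)-1-bromoprop-1-ene, C/C=C/Br
Why: In the Nozaki–Hiyama–Kishi reaction the alkenylchromium species should add to the aldehyde only, tolerating the methyl ketone and the free tertiary hydroxyl and retaining the E geometry; the new carbinol centre is oxidised in the next step, so its configuration is irrelevant.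

Step 3
Reactants: 4 (5S,8E)-5,7-dihydroxy-5-(propan-2-yl)dec-8-en-2-one
Product: 5 (5S,8E)-5-hydroxy-5-(propan-2-yl)dec-8-ene-2,7-dione
Conditions: activated MnO2 (excess), CH2Cl2, rt
Reagents that add atoms: none
Why: MnO2 oxidises only the allylic secondary alcohol, and its neutral conditions should spare the β-hydroxy ketone from dehydration, retro-aldol cleavage and oxa-Michael closure.

Step 4
Reactants: 5 (5S,8E)-5-hydroxy-5-(propan-2-yl)dec-8-ene-2,7-dione
Product: 6 4-[(4R)-2,2,4-tri(propan-2-yl)-6-[(1E)-prop-1-en-1-yl]-4H-1,3,2-dioxasilin-4-yl]butan-2-one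
Conditions: iPr2Si(OTf)2 (1.05 equiv), Et3N, CH2Cl2, −78 to 0 °C
Reagents that add atoms: diisopropylsilyl bis(trifluoromethanesulfonate), CC(C)[Si](OS(=O)(=O)C(F)(F)F)(OS(=O)(=O)C(F)(F)F)C(C)C
Why: The bis-triflate silylates the tertiary hydroxyl, the remaining Si–OTf activates the neighbouring enone carbonyl through a six-membered ring, and Et3N removes a C5 proton (soft enolisation, silyl enol ether formation with a silyl triflate and an amine), giving the cross-conjugated dienol ether with the C5=C6 geometry fixed by the ring.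

Step 5
Reactants: 6 4-[(4R)-2,2,4-tri(propan-2-yl)-6-[(1E)-prop-1-en-1-yl]-4H-1,3,2-dioxasilin-4-yl]butan-2-one
Product: 7 2-ethoxy-3-methyl-5-[(4R)-2,2,4-tri(propan-2-yl)-6-[(1E)-prop-1-en-1-yl]-4H-1,3,2-dioxasilin-4-yl]pent-1-en-3-ol (both C3 epimers)
Conditions: ethyl vinyl ether, t-BuLi, THF, −78 to 0 °C; then 6, −78 °C; H2O quench
Reagents that add atoms: ethyl vinyl ether (used as 1-ethoxyvinyllithium), C=COCC
Why: 1,2-Addition of the α-lithiated enol ether to the methyl ketone installs C10 and C9, the silyl dienol ether being inert to the organolithium at −78 °C; the new carbinol carbon (future C1) is ionised in the next step, so both epimers serve.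

Step 6
Reactants: 7 2-ethoxy-3-methyl-5-[(4R)-2,2,4-tri(propan-2-yl)-6-[(1E)-prop-1-en-1-yl]-4H-1,3,2-dioxasilin-4-yl]pent-1-en-3-ol
Product: 10 4β,6-(diisopropylsilylenedioxy)-5αH,8αH-dauc-6-en-10-one (trans-fused; C15 and C14 β), via 2-ethoxyallyl cation 8 (not isolated), via O-ethyl oxocarbenium ion 9 (not isolated)
Conditions: Tf2O, 2,6-lutidine, CH2Cl2, −78 to −40 °C; aq. NaHCO3 work-up
Reagents that add atoms: none
Why: O-triflation and ionisation of the tertiary carbinol give the 2-ethoxyallyl cation 8 (C1–C10–C9), which adds across the termini C5 and C8 of the tethered 2-silyloxydiene, concertedly or by attack of the silyl enol ether carbon C5 on C1 followed by closure of the enol ether carbon C9 onto C8 of the resulting silyloxyallyl cation, and the O-ethyl oxocarbenium ion 9 then loses its ethyl group to triflate. The closest known reaction type is the intramolecular (4+3) cycloaddition of 2-alkoxyallyl cations, generated from allylic alcohols or sulfones, with tethered 1,3-dienes. The cyclopentane closes in the 5-exo mode through the C2–C3–C4 tether (enol ether double bond exocyclic to the new ring) and the cycloheptane closes as the (4+3) ring, 7-endo with respect to the C7=C8 unit. C5 is controlled by C4, because the tether can reach only the diene face that carries the C3 arm, which puts H-5 cis to the isopropyl group and the C4 oxygen cis to C6; C1 follows from an extended transition state, since the compact one pushes the ethoxy group onto the silylene ring at C6, and this gives the trans ring fusion; C8 follows from the E propenyl geometry and suprafacial use of the diene, which puts H-8 cis to H-5. The step needs trans over cis fusion and (4+3) over (3+2) closure or proton loss: the bulky ring-bound silyloxy group at C6 disfavours the compact approach, and in the trans-disposed intermediate a (3+2) closure onto C6 would have to form a trans-bicyclo[3.3.0]octane.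

Step 7
Reactants: 10 4β,6-(diisopropylsilylenedioxy)-5αH,8αH-dauc-6-en-10-one
Product: 11 4β,6-(diisopropylsilylenedioxy)-5αH,8αH-dauca-6,9-dien-10-yl trifluoromethanesulfonate
Conditions: KHMDS, THF, −78 °C; then PhNTf2, −78 to 0 °C
Reagents that add atoms: N-phenylbis(trifluoromethanesulfonimide), O=S(=O)(N(c1ccccc1)S(=O)(=O)C(F)(F)F)C(F)(F)F
Why: C1 is quaternary, so the ketone can enolise only towards C9 and O-triflation of the potassium enolate gives a single enol triflate; the silyl enol ether is inert to the base.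

Step 8
Reactants: 11 4β,6-(diisopropylsilylenedioxy)-5αH,8αH-dauca-6,9-dien-10-yl trifluoromethanesulfonate
Product: 12 4β,6-(diisopropylsilylenedioxy)-5αH,8αH-dauca-6,9-diene
Conditions: Pd(OAc)2 (5 mol%), PPh3, HCO2H, n-Bu3N, DMF, 60 °C
Reagents that add atoms: none
Why: Palladium-catalysed formate reduction of the alkenyl triflate (oxidative addition, formate exchange, decarboxylation, reductive elimination) replaces OTf by H and leaves the C9=C10 alkene in place, the amine-buffered medium sparing the silyl enol ether.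

Step 9
Reactants: 12 4β,6-(diisopropylsilylenedioxy)-5αH,8αH-dauca-6,9-diene
Product: 13 4β-hydroxy-5αH,8αH-dauc-9-en-6-one
Conditions: HF·pyridine, pyridine, THF, 0 °C
Reagents that add atoms: none
Why: Fluoride cleaves both Si–O bonds and the enol is protonated at C7, giving the β-hydroxy ketone; the buffered, non-basic medium should avoid retro-aldol cleavage and epimerisation at C5.

Step 10
Reactants: 13 4β-hydroxy-5αH,8αH-dauc-9-en-6-one
Product: 14 5αH,8αH-dauc-9-ene-4β,6α-diol
Conditions: Me4NBH(OAc)3, MeCN/AcOH (1:1), −30 °C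
Reagents that add atoms: none
Why: In the Evans–Saksena reduction the acetoxyborohydride bound to the 4β-hydroxyl delivers hydride intramolecularly to the β face of the C6 carbonyl, which should give the 1,3-anti diol with the 6α-hydroxyl; the isolated alkene is not reduced.

Step 11
Reactants: 14 5αH,8αH-dauc-9-ene-4β,6α-diol
Product: 15 4β-hydroxy-5αH,8αH-dauc-9-en-6α-yl 3-methylbutanoate
Conditions: (iPrCH2CO)2O, Et3N, DMAP (cat.), CH2Cl2, 0 °C to rt
Reagents that add atoms: 3-methylbutanoic anhydride, CC(C)CC(=O)OC(=O)CC(C)C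
Why: DMAP-catalysed acylation takes place at the secondary 6α-hydroxyl only, the hindered tertiary 4β-hydroxyl being unreactive under these conditions.

Step 12
Reactants: 15 4β-hydroxy-5αH,8αH-dauc-9-en-6α-yl 3-methylbutanoate
Product: 17 8α,9α-epoxy-4β,10α-dihydroxydaucan-6α-yl 3-methylbutanoate, via allylic 10α-hydroperoxide 16 (not isolated)
Conditions: O2, hν (sodium lamp), tetraphenylporphyrin (cat.), Ti(OiPr)4 (10 mol%), 4 Å MS, CH2Cl2, −10 to 0 °C
Reagents that add atoms: oxygen, O=O
Why: In the Schenck ene reaction singlet oxygen can only abstract H-8 (C1 has no hydrogen), so it bonds to C10 on the same α face, anti to the axial C15 methyl, and shifts the double bond to C8=C9; titanium-catalysed oxygen transfer from the hydroperoxide to this allylic double bond, directed by the C10 oxygen, should then give the 8α,9α-epoxide syn to the 10α-hydroxyl.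

Step 13
Reactants: 17 8α,9α-epoxy-4β,10α-dihydroxydaucan-6α-yl 3-methylbutanoate
Product: 18 10α-acetoxy-8α,9α-epoxy-4β-hydroxydaucan-6α-yl 3-methylbutanoate
Conditions: Ac2O, pyridine, DMAP (cat.), CH2Cl2, rt
Reagents that add atoms: acetic anhydride, CC(=O)OC(C)=O
Why: DMAP-catalysed acetylation of the secondary 10α-hydroxyl gives the target, the tertiary 4β-hydroxyl staying free as in the target.

Compound list
1 | (S)-(+)-terpinen-4-ol, (1S)-4-methyl-1-(propan-2-yl)cyclohex-3-en-1-ol | CC1=CC[C@](O)(C(C)C)CC1 | starting material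
2 | secondary ozonide of 1 (1,2,4-trioxolane across the former C=C) | CC12CC[C@@](O)(C(C)C)CC(OO1)O2 | intermediate
3 | (3S)-3-hydroxy-6-oxo-3-(propan-2-yl)heptanal | O=CC[C@](O)(C(C)C)CCC(C)=O | intermediate
4 | (5S,8E)-5,7-dihydroxy-5-(propan-2-yl)dec-8-en-2-one (both C7 epimers) | C/C=C/C(O)C[C@](O)(C(C)C)CCC(C)=O | intermediate
5 | (5S,8E)-5-hydroxy-5-(propan-2-yl)dec-8-ene-2,7-dione | C/C=C/C(=O)C[C@](O)(C(C)C)CCC(C)=O | intermediate
6 | 4-[(4R)-2,2,4-tri(propan-2-yl)-6-[(1E)-prop-1-en-1-yl]-4H-1,3,2-dioxasilin-4-yl]butan-2-one | C/C=C/C1=C[C@](C(C)C)(CCC(C)=O)O[Si](C(C)C)(C(C)C)O1 | intermediate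
7 | 2-ethoxy-3-methyl-5-[(4R)-2,2,4-tri(propan-2-yl)-6-[(1E)-prop-1-en-1-yl]-4H-1,3,2-dioxasilin-4-yl]pent-1-en-3-ol (both C3 epimers) | C/C=C/C1=C[C@](C(C)C)(CCC(C)(O)C(=C)OCC)O[Si](C(C)C)(C(C)C)O1 | intermediate
8 | 2-ethoxyallyl cation from 7 (triflate ion pair) | C/C=C/C1=C[C@](C(C)C)(CC[C+](C)C(=C)OCC)O[Si](C(C)C)(C(C)C)O1.[O-]S(=O)(=O)C(F)(F)F | intermediate
9 | O-ethyl oxocarbenium ion of the cycloadduct (triflate ion pair) | CC[O+]=C1C[C@@H](C)C=C(O[Si](C(C)C)(C(C)C)O3)[C@@H]2[C@]1(C)CC[C@@]23C(C)C.[O-]S(=O)(=O)C(F)(F)F | intermediate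
10 | 4β,6-(diisopropylsilylenedioxy)-5αH,8αH-dauc-6-en-10-one | O=C1C[C@@H](C)C=C(O[Si](C(C)C)(C(C)C)O3)[C@@H]2[C@]1(C)CC[C@@]23C(C)C | intermediate
11 | 4β,6-(diisopropylsilylenedioxy)-5αH,8αH-dauca-6,9-dien-10-yl trifluoromethanesulfonate | O=S(=O)(OC1=C[C@@H](C)C=C(O[Si](C(C)C)(C(C)C)O3)[C@@H]2[C@]1(C)CC[C@@]23C(C)C)C(F)(F)F | intermediate
12 | 4β,6-(diisopropylsilylenedioxy)-5αH,8αH-dauca-6,9-diene | C1=C[C@@H](C)C=C(O[Si](C(C)C)(C(C)C)O3)[C@@H]2[C@]1(C)CC[C@@]23C(C)C | intermediate
13 | 4β-hydroxy-5αH,8αH-dauc-9-en-6-one | C1=C[C@@H](C)CC(=O)[C@@H]2[C@]1(C)CC[C@@]2(O)C(C)C | intermediate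
14 | 5αH,8αH-dauc-9-ene-4β,6α-diol | C1=C[C@@H](C)C[C@H](O)[C@@H]2[C@]1(C)CC[C@@]2(O)C(C)C | intermediate
15 | 4β-hydroxy-5αH,8αH-dauc-9-en-6α-yl 3-methylbutanoate | C1=C[C@@H](C)C[C@H](OC(=O)CC(C)C)[C@@H]2[C@]1(C)CC[C@@]2(O)C(C)C | intermediate
16 | 10α-hydroperoxy-4β-hydroxydauc-8-en-6α-yl 3-methylbutanoate | OO[C@@H]1C=C(C)C[C@H](OC(=O)CC(C)C)[C@@H]2[C@]1(C)CC[C@@]2(O)C(C)C | intermediate
17 | 8α,9α-epoxy-4β,10α-dihydroxydaucan-6α-yl 3-methylbutanoate | O[C@@H]1[C@@H]2O[C@]2(C)C[C@H](OC(=O)CC(C)C)[C@@H]2[C@]1(C)CC[C@@]2(O)C(C)C | intermediate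
18 | 10α-acetoxy-8α,9α-epoxy-4β-hydroxydaucan-6α-yl 3-methylbutanoate (CNP0137153.1) | CC(=O)O[C@@H]1[C@@H]2O[C@]2(C)C[C@H](OC(=O)CC(C)C)[C@@H]2[C@]1(C)CC[C@@]2(O)C(C)C | target

Total step count: 13. Longest linear sequence: 13 steps.

Steps most likely to fail

Step 6. The cation may lose a proton to a 2-ethoxydiene, add through the compact approach (eroding the trans ring fusion), or close by the (3+2) mode onto C6. The fallback replaces the alkoxyallyl cation by a metal-bound allyl cation from an allene, whose approach is governed by the ligand on the metal and which ends directly in the C9=C10 alkene. It sets out from 6: addition of ethynylmagnesium bromide to the methyl ketone should give the tertiary propargylic alcohol F1, and n-BuLi/ClCO2Me its methyl carbonate F2. Palladium-catalysed formate hydrogenolysis (Pd2(dba)3, PBu3, HCO2NH4) should then give the 1,1-disubstituted allene F3. A PtCl2-catalysed (or cationic gold(I)-catalysed) intramolecular allene–diene (4+3) cycloaddition, ending with a 1,2-hydrogen shift of the C10 metal carbene from C9, comes back to the route at 12, so that steps 7 and 8 fall away.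

Step 12. The ene reaction of a cis-disubstituted cycloheptene with singlet oxygen is slow and needs H-8 perpendicular to the alkene plane, so the sensitiser may bleach before conversion is complete. The fallback installs the C10 oxygen by epoxidation and then transposes it. It sets out from 15: mCPBA should epoxidise the C9=C10 bond from the α face, anti to the axial C15 methyl, to the 9α,10α-epoxide F4. A diethylaluminium 2,2,6,6-tetramethylpiperidide-induced syn elimination of H-8 (cis to the epoxide oxygen, the only β-hydrogen available) should then open it to the 10α-hydroxy-Δ8 allylic alcohol F5. A VO(acac)2/t-BuOOH hydroxyl-directed epoxidation comes back to the route at 17.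

Step 4. Enolisation may go the wrong way (at the C14 methyl or at the methyl ketone), or the hydroxy enone may close by oxa-Michael addition before silylation. The fallback consumes the methyl ketone first and then uses kinetic base enolisation. It sets out from 4: excess 1-ethoxyvinyllithium should add to the only carbonyl to give the triol F6, and MnO2 should oxidise the allylic alcohol to the hydroxy enone F7. LDA (3.1 equiv, −78 °C; α′-deprotonation at C5 with both alkoxides formed) followed by iPr2SiCl2 should silylate the enolate oxygen and close the six-membered ring onto the C4 alkoxide, coming back to the route at 7.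

Further compounds
F1 | step 6 | 3-methyl-5-[(4R)-2,2,4-tri(propan-2-yl)-6-[(1E)-prop-1-en-1-yl]-4H-1,3,2-dioxasilin-4-yl]pent-1-yn-3-ol | C/C=C/C1=C[C@](C(C)C)(CCC(C)(O)C#C)O[Si](C(C)C)(C(C)C)O1
F2 | step 6 | methyl carbonate of F1 | C/C=C/C1=C[C@](C(C)C)(CCC(C)(OC(=O)OC)C#C)O[Si](C(C)C)(C(C)C)O1
F3 | step 6 | (4R)-4-(3-methylpenta-3,4-dien-1-yl)-2,2,4-tri(propan-2-yl)-6-[(1E)-prop-1-en-1-yl]-4H-1,3,2-dioxasiline | C/C=C/C1=C[C@](C(C)C)(CCC(C)=C=C)O[Si](C(C)C)(C(C)C)O1
F4 | step 12 | 9α,10α-epoxy-4β-hydroxy-5αH,8αH-daucan-6α-yl 3-methylbutanoate | O1[C@@H]2[C@H]1[C@@H](C)C[C@H](OC(=O)CC(C)C)[C@@H]3[C@]2(C)CC[C@@]3(O)C(C)C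
F5 | step 12 | 4β,10α-dihydroxydauc-8-en-6α-yl 3-methylbutanoate | O[C@@H]1C=C(C)C[C@H](OC(=O)CC(C)C)[C@@H]2[C@]1(C)CC[C@@]2(O)C(C)C
F6 | step 4 | (6S,9E)-2-ethoxy-3-methyl-6-(propan-2-yl)undeca-1,9-diene-3,6,8-triol (epimer mixture at C3 and C8) | C/C=C/C(O)C[C@](O)(C(C)C)CCC(C)(O)C(=C)OCC
F7 | step 4 | (2E,6S)-10-ethoxy-6,9-dihydroxy-9-methyl-6-(propan-2-yl)undeca-2,10-dien-4-one (both C9 epimers) | C/C=C/C(=O)C[C@](O)(C(C)C)CCC(C)(O)C(=C)OCC
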